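**Plan**
Cuts, in retrosynthetic order: the ring bond C7–C8 (C8 radical onto C7 of a 3-(sulfonylmethyl)butenolide), then C5–C6 (vinylogous aldol), C1–C5 (vinyl addition, cleavage to CHO), C9–C10 (aldol); the side-chain bond C2–C3 is made last.
Enabling feature: O9 (on C9) and the acyl carbon C2 (on C1) are cis-1,3 on the cycloheptane, so they can be tied as a five-membered methyl acetal (oxolane O9–C9–C10–C1–C2). This temporary ring masks C9–OH and the C2 aldehyde and holds the C8 radical and the C5–C6 butenolide arm cis.
Forward: aldol (C9–C10), chelate-controlled vinyl addition (C1), oxolane, vinylogous aldol (C5, C6, butenolide), 7-exo radical closure C8 to C7 giving the cycloheptane and, by loss of PhSO2•, the α-methylene lactone, then acetal hydrolysis, (Z)-propenyl addition and oxidation.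
Stereochemistry: C9/C10 from the Ipc boron aldol; C1 from the magnesium 1,3-chelate; C5/C6 from the Cram-chelate vinylogous aldol; C7 from C6 (cis ring fusion); Z-alkene from (Z)-1-bromoprop-1-ene.

Key step: step 14

Remark: carbons are numbered as in guaianolides (ring C1, C5–C10; lactone C11–C13; ring methyl C14; side chain C2–C4, C15). The acetal carbon C2 in 7–9 and 15–19 is an anomeric mixture that converges in step 15, so it is left undefined in the SMILES.

Step 1
Reactants: 1 methyl 2,2-dimethoxyacetate
Product: 3 1,1-dimethoxybutan-2-one, via Weinreb amide 2 (not isolated)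
Conditions: MeNHOMe·HCl, i-PrMgCl, THF, −20 °C; then EtMgBr, 0 °C; aq. NH4Cl
Reagents that add atoms: ethylmagnesium bromide, CC[Mg]Br; N,O-dimethylhydroxylamine hydrochloride, CNOC.Cl (atoms kept in 2 only)
Why: Aminolysis of the ester by the magnesium amide gives the Weinreb amide, and Grignard addition stops at the ketone because the chelated tetrahedral intermediate collapses only on work-up (Weinreb ketone synthesis).

Step 2
Reactants: 3 1,1-dimethoxybutan-2-one; 4 2-[(4-methoxybenzyl)oxy]acetaldehyde
Product: 5 (3S,4S)-4-hydroxy-1,1-dimethoxy-5-[(4-methoxybenzyl)oxy]-3-methylpentan-2-one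
Conditions: (−)-Ipc2BOTf (Ipc = isopinocampheyl, from (+)-α-pinene), i-Pr2NEt, CH2Cl2, −78 °C; 4, −78 to −20 °C; H2O2, MeOH, pH 7 buffer
Reagents that add atoms: none
Why: Only the ethyl side can enolise, the Z-enol borinate reacts through a closed Zimmerman–Traxler transition state to give the syn aldol, and the Ipc ligands choose the aldehyde face so that C9 and C10 are set together (boron-mediated asymmetric aldol reaction).

Step 3
Reactants: 5 (3S,4S)-ketol
Product: 7 (3R,4S,5S)-2-methoxy-5-{[(4-methoxybenzyl)oxy]methyl}-4-methyl-3-vinyloxolan-3-ol, via diol 6 (not isolated)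
Conditions: CH2=CHMgBr (3 equiv), THF/CH2Cl2, −78 °C; aq. NH4Cl; then PPTS (cat.), CH2Cl2, 4 Å sieves, rt
Reagents that add atoms: vinylmagnesium bromide, C=C[Mg]Br
Why: The first equivalent of Grignard reagent forms a six-membered magnesium alkoxide chelate in which the α-methyl group (cis to the C8 arm) is axial, so vinyl adds to the opposite face and sets C1 as the 1,3-anti diol (chelation-controlled 1,2-addition); acid then lets the C9 hydroxyl close the five-membered methyl acetal by transacetalisation, and this order is needed because addition to the cyclic ketone would come from the wrong face.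

Step 4
Reactants: 7 oxolanol
Product: 8 (3R,4S,5S)-2-methoxy-3-(methoxymethoxy)-5-{[(4-methoxybenzyl)oxy]methyl}-4-methyl-3-vinyloxolane
Conditions: MOMCl, i-Pr2NEt, NaI (cat.), ClCH2CH2Cl, 50 °C
Reagents that add atoms: chloromethyl methyl ether, COCCl
Why: Alkylation of the hindered tertiary alcohol under amine/iodide conditions gives an ether that survives the following steps and supplies the chelating α-alkoxy group needed in step 10 (MOM protection).

Step 5
Reactants: 8 vinyl oxolane
Product: 9 (3S,4S,5S)-2-methoxy-3-(methoxymethoxy)-5-{[(4-methoxybenzyl)oxy]methyl}-4-methyloxolane-3-carbaldehyde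
Conditions: OsO4 (cat.), NaIO4, 2,6-lutidine, dioxane/H2O, rt
Reagents that add atoms: sodium periodate (oxygen source, relayed by OsO4), [Na+].[O-]I(=O)(=O)=O
Why: Dihydroxylation of the only alkene and periodate cleavage in the same flask should give the non-enolisable α-alkoxy aldehyde without touching the PMB ether or the acetals (Lemieux–Johnson oxidation).

Step 6
Reactants: 10 2-(bromomethyl)acrylic acid
Product: 11 2-[(phenylsulfonyl)methyl]acrylic acid
Conditions: PhSO2Na, MeOH, reflux
Reagents that add atoms: sodium benzenesulfinate, [Na+].[O-]S(=O)c1ccccc1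
Why: The soft sulfinate displaces the allylic bromide (SN2 or SN2', same product) to give the allyl sulfone that later serves as the radical leaving group.

Step 7
Reactants: 11 2-[(phenylsulfonyl)methyl]acrylic acid
Product: 12 allyl 2-[(phenylsulfonyl)methyl]acrylate
Conditions: allyl alcohol, TsOH (cat.), toluene, reflux, Dean–Stark trap
Reagents that add atoms: prop-2-en-1-ol, C=CCO
Why: Acid-catalysed esterification with removal of water avoids nucleophilic catalysts that could attack the 2-(sulfonylmethyl)acrylate in an SN2' sense (Fischer esterification).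

Step 8
Reactants: 12 allyl 2-[(phenylsulfonyl)methyl]acrylate
Product: 13 3-[(phenylsulfonyl)methyl]furan-2(5H)-one
Conditions: second-generation Grubbs catalyst RuCl2(=CHPh)(H2IMes)(PCy3) (5 mol%), toluene, 80 °C, 0.01 M
Reagents that add atoms: none
Why: Ring-closing metathesis between the allyl and the 1,1-disubstituted acrylate alkenes closes the five-membered butenolide with loss of ethene, as is known for allyl methacrylates.

Step 9
Reactants: 13 3-[(phenylsulfonyl)methyl]furan-2(5H)-one
Product: 14 trimethyl({3-[(phenylsulfonyl)methyl]furan-2-yl}oxy)silane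
Conditions: TMSOTf, Et3N, CH2Cl2, 0 °C; pentane extraction, used crude
Reagents that add atoms: trimethylsilyl trifluoromethanesulfonate, C[Si](C)(C)OS(=O)(=O)C(F)(F)F
Why: O-Silylation followed by γ-deprotonation gives the aromatic 2-silyloxyfuran, the thermodynamically favoured dienol ether (soft enolisation).

Step 10
Reactants: 9 oxolane carbaldehyde; 14 silyloxyfuran
Product: 15 (5R)-5-[(S)-hydroxy{(3S,4S,5S)-2-methoxy-3-(methoxymethoxy)-5-{[(4-methoxybenzyl)oxy]methyl}-4-methyloxolan-3-yl}methyl]-3-[(phenylsulfonyl)methyl]furan-2(5H)-one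
Conditions: MgBr2·OEt2 (3 equiv), CH2Cl2, −78 °C (9 precomplexed); 14, −78 to −30 °C; aq. citric acid
Reagents that add atoms: none
Why: The furan γ-carbon adds to the aldehyde while MgBr2 ties the aldehyde oxygen to the α-OMOM oxygen (Cram chelate), so the nucleophile enters past the smaller C2 flank, away from C10 whose methyl is cis to the formyl group, which sets C5 syn to the C1 oxygen, and the open transition state should give the usual threo relation of C5–O and C6–O (chelation-controlled vinylogous Mukaiyama aldol reaction).

Step 11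
Reactants: 15 carbinol
Product: 16 (S)-[(3S,4S,5S)-2-methoxy-3-(methoxymethoxy)-5-{[(4-methoxybenzyl)oxy]methyl}-4-methyloxolan-3-yl][(2R)-5-oxo-4-[(phenylsulfonyl)methyl]-2,5-dihydrofuran-2-yl]methyl 3-methylbutanoate
Conditions: 3-methylbutanoic anhydride, DMAP (0.2 equiv), pyridine, CH2Cl2, 0 °C to rt
Reagents that add atoms: 3-methylbutanoic anhydride, CC(C)CC(=O)OC(=O)CC(C)C
Why: Acyl transfer to the only free hydroxyl under weakly basic conditions installs the isovalerate while avoiding γ-deprotonation of the butenolide and β-elimination (DMAP-catalysed acylation).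

Step 12
Reactants: 16 PMB ether
Product: 17 primary alcohol: 16 with the PMB ether cleaved to CH2OH (C8–OH)
Conditions: DDQ, CH2Cl2/pH 7 buffer (10:1), 0 °C
Reagents that add atoms: none
Why: Single-electron oxidation of the electron-rich benzyl ether and hydrolysis free the C8 hydroxyl, while the sulfone, acetals, ester and electron-poor butenolide are inert (oxidative PMB cleavage).

Step 13
Reactants: 17 primary alcohol
Product: 18 primary iodide: 17 with CH2OH replaced by CH2I (C8–I)
Conditions: I2, PPh3, imidazole, CH2Cl2, 0 °C to rt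
Reagents that add atoms: iodine, II
Why: The alkoxyphosphonium salt of the only free alcohol is displaced by iodide to give the radical precursor (Garegg–Samuelsson iodination).

Step 14
Reactants: 18 primary iodide
Product: 19 cyclised lactone: cis-fused α-methylene-γ-butyrolactone on the cycloheptane, O9–C2H(OMe) acetal bridge, C1–OMOM, C5–O-isovaleryl; ring stereocentres as in 22
Conditions: Bu3SnSnBu3 (1.5 equiv), hν (sunlamp), benzene, 80 °C, 0.005 M
Reagents that add atoms: none
Why: Proposed new method: a tin radical from photolysed Bu3SnSnBu3 abstracts iodine to give the primary C8 radical, which adds to C7, the β-carbon of the butenolide, and the resulting C11 radical expels the benzenesulfonyl radical from C13 (β-scission), so that the exocyclic C11=C13 double bond of the α-methylene lactone appears in the same event while PhSO2• carries the chain by attacking the ditin. The closest known chemistry is radical allylation of alkyl iodides with 2-(sulfonylmethyl)acrylates (addition–fragmentation, SH2') and 5-exo or 6-exo radical cyclisations ended by loss of a sulfonyl radical; here the same sequence closes a seven-membered ring onto a butenolide. The ring closes 7-exo-trig (C8 onto C7, C11 stays outside the new ring) and the cycloheptane forms as part of an oxabicyclo[4.2.1]nonane held by the O9–C2 acetal bridge. C7 is the only new stereocentre and is fixed by C6, because the five-atom tether can reach only the butenolide face that carries C5, so the lactone is cis-fused. The step needs ring closure to outrun 1,5-hydrogen transfer from C5–H and simple reduction; the cis-1,3 placement of the C8 radical and the C5 arm on the oxolane, the polarity match of a nucleophilic alkyl radical with the electron-poor alkene, and the absence of a hydrogen donor should secure this.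

Step 15
Reactants: 19 cyclised lactone
Product: 20 lactol: 19 with C2–OMe replaced by C2–OH and C1–OMOM by C1–OH (in equilibrium with the open C9-hydroxy C2-aldehyde)
Conditions: 2 M aq. HCl/THF (1:2), 40 °C
Reagents that add atoms: water, O
Why: Aqueous acid hydrolyses the methyl acetal to the lactol and removes the tertiary MOM ether, while the isovalerate and the α-methylene lactone should be stable under these conditions (acetal hydrolysis).

Step 16
Reactants: 20 lactol
Product: 21 allylic alcohol: ring as in 22, C9–OH and C1–OH free, C1 bearing CH(OH)–CH=CH–CH3 (Z), C2 epimers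
Conditions: (Z)-1-bromoprop-1-ene, CrCl2 (6 equiv), NiCl2 (5 mol%), DMSO, rt
Reagents that add atoms: (Z)-1-bromoprop-1-ene, C/C=C\Br
Why: The alkenylchromium species formed from the (Z)-bromide with retention of geometry adds only to the aldehyde form of the lactol and ignores the ester, the lactone and the free hydroxyls, and the new carbinol centre is oxidised in the next step so its configuration does not matter (Nozaki–Hiyama–Kishi reaction).

Step 17
Reactants: 21 allylic alcohol
Product: 22 target CNP0186412.2
Conditions: activated MnO2 (20 equiv), CH2Cl2, rt, dark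
Reagents that add atoms: none
Why: Activated MnO2 oxidises only the allylic alcohol, leaving the secondary C9 and tertiary C1 alcohols untouched, and should keep the Z geometry to give the Z-enone (chemoselective allylic oxidation).

**Compound list**
1 | methyl 2,2-dimethoxyacetate | COC(OC)C(=O)OC | starting material
2 | N,2,2-trimethoxy-N-methylacetamide (Weinreb amide) | COC(OC)C(=O)N(C)OC | intermediate
3 | 1,1-dimethoxybutan-2-one | CCC(=O)C(OC)OC | intermediate
4 | 2-[(4-methoxybenzyl)oxy]acetaldehyde | O=CCOCc1ccc(OC)cc1 | starting material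
5 | (3S,4S)-4-hydroxy-1,1-dimethoxy-5-[(4-methoxybenzyl)oxy]-3-methylpentan-2-one | COC(OC)C(=O)[C@@H](C)[C@H](O)COCc1ccc(OC)cc1 | intermediate
6 | (3R,4S,5S)-3-(dimethoxymethyl)-6-[(4-methoxybenzyl)oxy]-4-methylhex-1-ene-3,5-diol | C=C[C@](O)(C(OC)OC)[C@@H](C)[C@H](O)COCc1ccc(OC)cc1 | intermediate
7 | (3R,4S,5S)-2-methoxy-5-{[(4-methoxybenzyl)oxy]methyl}-4-methyl-3-vinyloxolan-3-ol (C2 anomers) | C=C[C@]1(O)C(OC)O[C@H](COCc2ccc(OC)cc2)[C@@H]1C | intermediate
8 | (3R,4S,5S)-2-methoxy-3-(methoxymethoxy)-5-{[(4-methoxybenzyl)oxy]methyl}-4-methyl-3-vinyloxolane | C=C[C@]1(OCOC)C(OC)O[C@H](COCc2ccc(OC)cc2)[C@@H]1C | intermediate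
9 | (3S,4S,5S)-2-methoxy-3-(methoxymethoxy)-5-{[(4-methoxybenzyl)oxy]methyl}-4-methyloxolane-3-carbaldehyde | O=C[C@]1(OCOC)C(OC)O[C@H](COCc2ccc(OC)cc2)[C@@H]1C | intermediate
10 | 2-(bromomethyl)acrylic acid | C=C(CBr)C(=O)O | starting material
11 | 2-[(phenylsulfonyl)methyl]acrylic acid | C=C(CS(=O)(=O)c1ccccc1)C(=O)O | intermediate
12 | allyl 2-[(phenylsulfonyl)methyl]acrylate | C=CCOC(=O)C(=C)CS(=O)(=O)c1ccccc1 | intermediate
13 | 3-[(phenylsulfonyl)methyl]furan-2(5H)-one | O=C1OCC=C1CS(=O)(=O)c1ccccc1 | intermediate
14 | trimethyl({3-[(phenylsulfonyl)methyl]furan-2-yl}oxy)silane | C[Si](C)(C)Oc1occc1CS(=O)(=O)c2ccccc2 | intermediate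
15 | (5R)-5-[(S)-hydroxy{(3S,4S,5S)-2-methoxy-3-(methoxymethoxy)-5-{[(4-methoxybenzyl)oxy]methyl}-4-methyloxolan-3-yl}methyl]-3-[(phenylsulfonyl)methyl]furan-2(5H)-one | COc1ccc(COC[C@H]2OC(OC)[C@@](OCOC)([C@@H](O)[C@@H]3OC(=O)C(CS(=O)(=O)c4ccccc4)=C3)[C@H]2C)cc1 | intermediate
16 | 3-methylbutanoate of 15 at the carbinol oxygen (C5–O-isovaleryl) | COc1ccc(COC[C@H]2OC(OC)[C@@](OCOC)([C@@H](OC(=O)CC(C)C)[C@@H]3OC(=O)C(CS(=O)(=O)c4ccccc4)=C3)[C@H]2C)cc1 | intermediate
17 | primary alcohol: 16 with the PMB ether cleaved (5-hydroxymethyl oxolane) | OC[C@H]1OC(OC)[C@@](OCOC)([C@@H](OC(=O)CC(C)C)[C@@H]2OC(=O)C(CS(=O)(=O)c3ccccc3)=C2)[C@H]1C | intermediate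
18 | primary iodide: 17 with CH2I in place of CH2OH | IC[C@H]1OC(OC)[C@@](OCOC)([C@@H](OC(=O)CC(C)C)[C@@H]2OC(=O)C(CS(=O)(=O)c3ccccc3)=C2)[C@H]1C | intermediate
19 | cyclised lactone: cis-fused α-methylene-γ-butyrolactone on the cycloheptane, O9–C2H(OMe) bridge, C1–OMOM, C5–O-isovaleryl, ring stereocentres as in 22 | C=C1C(=O)O[C@@H]2[C@H]1C[C@@H](O3)[C@H](C)[C@@](OCOC)(C3OC)[C@H]2OC(=O)CC(C)C | intermediate
20 | lactol: 19 with C2–OH and C1–OH (C2 anomers) | C=C1C(=O)O[C@@H]2[C@H]1C[C@@H](O3)[C@H](C)[C@@](O)(C3O)[C@H]2OC(=O)CC(C)C | intermediate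
21 | allylic alcohol: 22 with C2 as CH(OH) (C2 epimers), Z-alkene | C=C1C(=O)O[C@@H]2[C@H]1C[C@@H](O)[C@H](C)[C@@](O)(C(O)/C=C\C)[C@H]2OC(=O)CC(C)C | intermediate
22 | CNP0186412.2 | C=C1C(=O)O[C@@H]2[C@H]1C[C@@H](O)[C@H](C)[C@@](O)(C(=O)/C=C\C)[C@H]2OC(=O)CC(C)C | target

Total step count: 17. Longest linear sequence: 13 steps (steps 1–5 and 10–17).

**Steps most likely to fail**

Step 14. The C8 radical may be lost before the ring closes, by 1,5-hydrogen transfer from C5–H or by slow closure of the bridged seven-membered ring followed by chain termination. The fallback is polar and uses known chemistry to make the same bond. It sets out from alcohol 17. Dess–Martin oxidation gives aldehyde F1. Zerovalent palladium (Pd(PPh3)4) ionises the allylic sulfone and Et2Zn turns the π-allyl complex into an allylzinc that adds through C7 to the C8 aldehyde (intramolecular carbonyl allylation, the classical way to medium-ring α-methylene lactones), giving alcohol F2. Phenyl chlorothionoformate and pyridine give thionocarbonate F3, and (Me3Si)3SiH with AIBN removes the C8 oxygen (Barton–McCombie deoxygenation). This comes back to the route at 19.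

Step 10. Chelate and non-chelate pathways may compete so that facial or threo/erythro selectivity is poor, or the Lewis acid may ionise the methyl acetal before the hindered aldehyde reacts. The fallback builds the butenolide stepwise and sets out from aldehyde 9. MgBr2·OEt2-mediated addition of (Z)-tributyl[3-(tert-butyldimethylsilyloxy)allyl]stannane (chelate-controlled syn,syn γ-alkoxyallylation) gives allylic silyl ether F4. Isovalerylation as in step 11 gives ester F5, and HF·pyridine frees the C6 hydroxyl to give alcohol F6. Esterification with acid 11 (DCC, cat. DMAP, 0 °C) gives acrylate F7. Ring-closing metathesis with the second-generation Grubbs catalyst RuCl2(=CHPh)(H2IMes)(PCy3) closes the butenolide and comes back to the route at 16.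

Step 16. The bridged lactol may open too slowly, or the hindered α-hydroxy aldehyde may not be attacked by the alkenylchromium species, so that conversion stalls and α-ketol rearrangement takes over. The fallback sets out from lactol 20. (Z)-Prop-1-enyllithium, made from (Z)-1-bromoprop-1-ene and t-BuLi at −78 °C with retention, is transmetalated with CeCl3. The organocerium reagent, used in excess at −78 °C, adds to the lactolate/aldehyde without touching the esters. This comes back to the route at 21 and makes no new compound.

Further compounds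
F1 | step 14 | aldehyde: 17 with CH2OH oxidised to CHO (C8 aldehyde) | O=C[C@H]1OC(OC)[C@@](OCOC)([C@@H](OC(=O)CC(C)C)[C@@H]2OC(=O)C(CS(=O)(=O)c3ccccc3)=C2)[C@H]1C
F2 | step 14 | C8-hydroxy analogue of 19 (C8 epimers) | C=C1C(=O)O[C@@H]2[C@H]1C(O)[C@@H](O3)[C@H](C)[C@@](OCOC)(C3OC)[C@H]2OC(=O)CC(C)C
F3 | step 14 | O-phenyl thionocarbonate of F2 | C=C1C(=O)O[C@@H]2[C@H]1C(OC(=S)Oc4ccccc4)[C@@H](O3)[C@H](C)[C@@](OCOC)(C3OC)[C@H]2OC(=O)CC(C)C
F4 | step 10 | allylation adduct: C5–OH, C6–OTBS, C7=CH2 vinyl on the oxolane core of 9 | COc1ccc(COC[C@H]2OC(OC)[C@@](OCOC)([C@@H](O)[C@H](O[Si](C)(C)C(C)(C)C)C=C)[C@H]2C)cc1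
F5 | step 10 | isovalerate of F4 | COc1ccc(COC[C@H]2OC(OC)[C@@](OCOC)([C@@H](OC(=O)CC(C)C)[C@H](O[Si](C)(C)C(C)(C)C)C=C)[C@H]2C)cc1
F6 | step 10 | allylic alcohol: F5 with the C6 silyl ether removed | COc1ccc(COC[C@H]2OC(OC)[C@@](OCOC)([C@@H](OC(=O)CC(C)C)[C@H](O)C=C)[C@H]2C)cc1
F7 | step 10 | 2-[(phenylsulfonyl)methyl]acrylate of F6 | COc1ccc(COC[C@H]2OC(OC)[C@@](OCOC)([C@@H](OC(=O)CC(C)C)[C@H](OC(=O)C(=C)CS(=O)(=O)c3ccccc3)C=C)[C@H]2C)cc1
F0 | step 16 | none | none
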